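The furan ring is taken apart at two bonds, C2–C3 and O1–C2, which isolates C2 with its guaiacyl ring as a one-carbon unit. Because this carbon sits between the ring oxygen and C3, an aryl-stabilised sulfur ylide can deliver it to a four-atom o-quinone methide (O1–C7a–C3a–C3) and build the dihydrofuran ring of the benzofuran in a single [4+1] operation. The annulation partners are a 2-(1-tosylethyl)phenol derived from dihydroconiferyl alcohol, whose methyl group later becomes the formyl carbon, and a MOM-protected vanillyl dimethylsulfonium bromide. Dehydrogenation, methyl oxidation and one acidic deprotection finish the synthesis.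

Key step: step 9

Remark on the chemistry: the target has no stereocentre; the two stereocentres made in step 9 are formed as a racemate (trans, written 2S*,3S*) and are removed in step 10.

Step 1
Reactants: 1 dihydroconiferyl alcohol
Product: 2 4-[3-(tert-butyldimethylsilyloxy)propyl]-2-methoxyphenol
Conditions: TBSCl (1.05 equiv), imidazole, CH2Cl2, 0 °C
Reagents that add atoms: tert-butyldimethylsilyl chloride, CC(C)(C)[Si](C)(C)Cl
Why: Silyl ether formation with TBSCl/imidazole is chemoselective for the primary alcohol, because the guaiacol hydroxyl is hydrogen-bonded to the neighbouring methoxy group, is not deprotonated by imidazole and is silylated much more slowly at 0 °C.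

Step 2
Reactants: 2 4-[3-(tert-butyldimethylsilyloxy)propyl]-2-methoxyphenol
Product: 3 5-[3-(tert-butyldimethylsilyloxy)propyl]-2-hydroxy-3-methoxybenzaldehyde
Conditions: MgCl2, Et3N, (CH2O)n, MeCN, reflux; then cold aq. citric acid
Reagents that add atoms: paraformaldehyde (formaldehyde), C=O
Why: Casnati–Skattebøl ortho-formylation: the magnesium phenoxide delivers formaldehyde to the only free position ortho to oxygen (para is blocked by the side chain) and the benzylic alkoxide is oxidised by hydride transfer to a second formaldehyde, under conditions that leave the silyl ether untouched.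

Step 3
Reactants: 3 5-[3-(tert-butyldimethylsilyloxy)propyl]-2-hydroxy-3-methoxybenzaldehyde
Product: 4 2-(1-hydroxyethyl)-6-methoxy-4-[3-(tert-butyldimethylsilyloxy)propyl]phenol (racemic)
Conditions: MeMgBr (2.5 equiv), THF, 0 °C → rt; aq. NH4Cl
Reagents that add atoms: methylmagnesium bromide, C[Mg]Br
Why: Grignard addition to the aldehyde, after the first equivalent has deprotonated the phenol, gives the secondary benzylic alcohol as a racemate, which suffices because this carbon becomes trigonal again in step 9.

Step 4
Reactants: 4 2-(1-hydroxyethyl)-6-methoxy-4-[3-(tert-butyldimethylsilyloxy)propyl]phenol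
Product: 5 2-methoxy-6-[1-(p-tolylsulfonyl)ethyl]-4-[3-(tert-butyldimethylsilyloxy)propyl]phenol (racemic)
Conditions: p-TolSO2H (1.5 equiv, freshly liberated from TolSO2Na), CH2Cl2, 4 Å MS, 0 °C → rt
Reagents that add atoms: p-toluenesulfinic acid, Cc1ccc(S(=O)O)cc1
Why: Acid-promoted SN1-type substitution of the o-hydroxybenzylic alcohol: the sulfinic acid ionises the carbinol with help from the ortho-hydroxyl group and sulfinate captures the cation at sulfur to give the racemic sulfone, while the weak acid in dry CH2Cl2 should leave the primary silyl ether in place.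

Step 5
Reactants: 6 vanillin
Product: 7 3-methoxy-4-(methoxymethoxy)benzaldehyde
Conditions: MOMCl, iPr2NEt, CH2Cl2, 0 °C → rt
Reagents that add atoms: chloromethyl methyl ether, COCCl
Why: O-Alkylation of the phenol (Williamson-type acetal protection) gives a MOM ether that is stable to hydride, base, DDQ and SeO2 and is removed by acid at the end.

Step 6
Reactants: 7 3-methoxy-4-(methoxymethoxy)benzaldehyde
Product: 8 [3-methoxy-4-(methoxymethoxy)phenyl]methanol
Conditions: NaBH4, MeOH, 0 °C
Reagents that add atoms: none
Why: Borohydride reduction of the aryl aldehyde to the benzylic alcohol, with no other reducible group present.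

Step 7
Reactants: 8 [3-methoxy-4-(methoxymethoxy)phenyl]methanol
Product: 9 4-(bromomethyl)-2-methoxy-1-(methoxymethoxy)benzene
Conditions: CBr4, PPh3, CH2Cl2, 0 °C; Ph3PO precipitated with hexane/Et2O, filtrate used at once
Reagents that add atoms: carbon tetrabromide, BrC(Br)(Br)Br
Why: The Appel reaction converts the benzylic alcohol into the bromide under neutral conditions, which spares the acid-labile acetal from hydrogen bromide.

Step 8
Reactants: 9 4-(bromomethyl)-2-methoxy-1-(methoxymethoxy)benzene
Product: 10 dimethyl[3-methoxy-4-(methoxymethoxy)benzyl]sulfonium bromide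
Conditions: Me2S (5 equiv), acetone, rt, dark; precipitate washed with Et2O
Reagents that add atoms: dimethyl sulfide, CSC
Why: SN2 S-alkylation of dimethyl sulfide by the activated benzylic bromide gives the sulfonium salt, which precipitates from acetone and is thereby freed from neutral impurities.

Step 9
Reactants: 5 2-methoxy-6-[1-(p-tolylsulfonyl)ethyl]-4-[3-(tert-butyldimethylsilyloxy)propyl]phenol; 10 dimethyl[3-methoxy-4-(methoxymethoxy)benzyl]sulfonium bromide
Product: 14 tert-butyl{3-[(2S*,3S*)-7-methoxy-2-[3-methoxy-4-(methoxymethoxy)phenyl]-3-methyl-2,3-dihydro-1-benzofuran-5-yl]propoxy}dimethylsilane (racemic trans isomer), via o-quinone methide 11 (not isolated), via sulfonium ylide 12 (not isolated), via phenoxide–sulfonium betaine 13 (not isolated)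
Conditions: Cs2CO3 (4 equiv), CH2Cl2, 0 °C → rt; 5 added slowly to 10 (2 equiv) and base
Reagents that add atoms: none
Why: Cs2CO3 converts 5 into its phenoxide, which expels p-toluenesulfinate by 1,4-elimination to give o-quinone methide 11, and deprotonates 10 at the benzylic carbon to ylide 12; the ylide carbon adds to the exocyclic carbon of 11 (C2–C3 bond) with rearomatisation to betaine 13, whose phenoxide displaces dimethyl sulfide (O1–C2 bond). The closest known reaction type is the formal [4+1] annulation of sulfur ylides with o-quinone methides released by base from 2-(1-sulfonylalkyl)phenols, which gives trans-2,3-dihydrobenzofurans. The dihydrofuran ring closes by an intramolecular SN2 O-alkylation in the 5-exo-tet mode with inversion at C2. C3 is created in the conjugate addition and C2 in the displacement; the sulfonium-bearing carbon of 13 can epimerise by proton transfer, and closure through the transition state that keeps aryl and methyl on opposite faces gives the trans racemate (2S*,3S*), a substrate control that is not critical because step 10 removes both centres. The step needs C-attack at the exocyclic carbon followed by O-alkylation, instead of O-benzylation of the phenoxide of 5, rearrangement of the ylide or dimerisation of 11; the gain of aromaticity directs the 1,4-addition, the phenoxide of 13 sits five atoms from the leaving group, and slow addition of 5 to an excess of 10 keeps the ylide in excess over 11.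

Step 10
Reactants: 14 trans-2-aryl-3-methyl-2,3-dihydrobenzofuran
Product: 15 tert-butyl{3-[7-methoxy-2-[3-methoxy-4-(methoxymethoxy)phenyl]-3-methyl-1-benzofuran-5-yl]propoxy}dimethylsilane
Conditions: DDQ (1.3 equiv), dry 1,4-dioxane, 90 °C
Reagents that add atoms: none
Why: DDQ dehydrogenation: hydride abstraction from C2–H (benzylic, next to oxygen, stabilised by the para-oxygenated aryl ring) and loss of the C3 proton aromatise the furan ring and erase both stereocentres.

Step 11
Reactants: 15 2-aryl-3-methylbenzofuran
Product: 16 5-[3-(tert-butyldimethylsilyloxy)propyl]-7-methoxy-2-[3-methoxy-4-(methoxymethoxy)phenyl]-1-benzofuran-3-carbaldehyde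
Conditions: SeO2 (2.5 equiv), 1,4-dioxane, reflux
Reagents that add atoms: selenium dioxide, O=[Se]=O
Why: Riley oxidation with SeO2: the 3-methyl group is allylic to the enol-ether-like C2=C3 bond of the benzofuran and is the only such position, so ene reaction and [2,3]-shift should oxidise it to the conjugated aldehyde, which resists further oxidation.

Step 12
Reactants: 16 protected benzofuran-3-carbaldehyde
Product: 17 2-(4-hydroxy-3-methoxyphenyl)-5-(3-hydroxypropyl)-7-methoxy-1-benzofuran-3-carbaldehyde (target)
Conditions: 3 M aq. HCl, THF, 50 °C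
Reagents that add atoms: none
Why: Acid hydrolysis cleaves the aryl MOM acetal and the primary silyl ether in one operation, while the aryl methyl ethers, the benzofuran and the conjugated aldehyde are stable to dilute aqueous acid.

Compound list
1 | dihydroconiferyl alcohol, 4-(3-hydroxypropyl)-2-methoxyphenol | COc1cc(CCCO)ccc1O | starting material
2 | 4-[3-(tert-butyldimethylsilyloxy)propyl]-2-methoxyphenol | COc1cc(CCCO[Si](C)(C)C(C)(C)C)ccc1O | intermediate
3 | 5-[3-(tert-butyldimethylsilyloxy)propyl]-2-hydroxy-3-methoxybenzaldehyde | COc1cc(CCCO[Si](C)(C)C(C)(C)C)cc(C=O)c1O | intermediate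
4 | 2-(1-hydroxyethyl)-6-methoxy-4-[3-(tert-butyldimethylsilyloxy)propyl]phenol, racemic | COc1cc(CCCO[Si](C)(C)C(C)(C)C)cc(C(C)O)c1O | intermediate
5 | 2-methoxy-6-[1-(p-tolylsulfonyl)ethyl]-4-[3-(tert-butyldimethylsilyloxy)propyl]phenol, racemic | COc1cc(CCCO[Si](C)(C)C(C)(C)C)cc(C(C)S(=O)(=O)c2ccc(C)cc2)c1O | intermediate
6 | vanillin | COc1cc(C=O)ccc1O | starting material
7 | 3-methoxy-4-(methoxymethoxy)benzaldehyde | COCOc1ccc(C=O)cc1OC | intermediate
8 | [3-methoxy-4-(methoxymethoxy)phenyl]methanol | COCOc1ccc(CO)cc1OC | intermediate
9 | 4-(bromomethyl)-2-methoxy-1-(methoxymethoxy)benzene | COCOc1ccc(CBr)cc1OC | intermediate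
10 | dimethyl[3-methoxy-4-(methoxymethoxy)benzyl]sulfonium bromide | C[S+](C)Cc1ccc(OCOC)c(OC)c1.[Br-] | intermediate
11 | o-quinone methide, 6-ethylidene-2-methoxy-4-[3-(tert-butyldimethylsilyloxy)propyl]cyclohexa-2,4-dien-1-one, exocyclic alkene geometry not controlled | COC1=CC(CCCO[Si](C)(C)C(C)(C)C)=CC(=CC)C1=O | intermediate
12 | sulfonium ylide, dimethylsulfonium [3-methoxy-4-(methoxymethoxy)phenyl]methylide | C[S+](C)[CH-]c1ccc(OCOC)c(OC)c1 | intermediate
13 | phenoxide–sulfonium betaine, racemic; the diastereomer that closes to 14 is shown, and it can epimerise at the sulfonium-bearing carbon | C[C@@H](c1cc(CCCO[Si](C)(C)C(C)(C)C)cc(OC)c1[O-])[C@H](c1ccc(OCOC)c(OC)c1)[S+](C)C | intermediate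
14 | tert-butyl{3-[(2S*,3S*)-7-methoxy-2-[3-methoxy-4-(methoxymethoxy)phenyl]-3-methyl-2,3-dihydro-1-benzofuran-5-yl]propoxy}dimethylsilane, racemic trans isomer, relative configuration shown | C[C@@H]1[C@@H](c2ccc(OCOC)c(OC)c2)Oc2c(OC)cc(CCCO[Si](C)(C)C(C)(C)C)cc21 | intermediate
15 | tert-butyl{3-[7-methoxy-2-[3-methoxy-4-(methoxymethoxy)phenyl]-3-methyl-1-benzofuran-5-yl]propoxy}dimethylsilane | Cc1c(-c2ccc(OCOC)c(OC)c2)oc2c(OC)cc(CCCO[Si](C)(C)C(C)(C)C)cc12 | intermediate
16 | 5-[3-(tert-butyldimethylsilyloxy)propyl]-7-methoxy-2-[3-methoxy-4-(methoxymethoxy)phenyl]-1-benzofuran-3-carbaldehyde | O=Cc1c(-c2ccc(OCOC)c(OC)c2)oc2c(OC)cc(CCCO[Si](C)(C)C(C)(C)C)cc12 | intermediate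
17 | 2-(4-hydroxy-3-methoxyphenyl)-5-(3-hydroxypropyl)-7-methoxy-1-benzofuran-3-carbaldehyde | COc1cc(-c2oc3c(OC)cc(CCCO)cc3c2C=O)ccc1O | target

Total step count: 12.
Longest linear sequence: 8 steps (steps 1–4, then 9–12; the sulfonium branch, steps 5–8 then 9–12, is equally long).

Steps most likely to fail

Step 9. The ylide may be lost by [2,3]-sigmatropic rearrangement through the S-methylide, or the sulfonium salt may benzylate the phenoxide of 5 before sulfinate is expelled. The o-quinone methide may also dimerise or tautomerise to the vinylphenol when the ylide concentration is low. The fallback replaces the annulation by a reductive ketone–ester coupling; it sets out from 4 and 7 and comes back to the route at 15. Diol 4 would be oxidised at the benzylic carbinol with activated MnO2 (CH2Cl2, rt) to 1-{2-hydroxy-3-methoxy-5-[3-(tert-butyldimethylsilyloxy)propyl]phenyl}ethan-1-one F1. Aldehyde 7 would be oxidised under Pinnick conditions (NaClO2, NaH2PO4, 2-methyl-2-butene, t-BuOH/H2O) to 3-methoxy-4-(methoxymethoxy)benzoic acid F2. Steglich esterification of the two (EDC·HCl, DMAP, CH2Cl2) should give 2-acetyl-6-methoxy-4-[3-(tert-butyldimethylsilyloxy)propyl]phenyl 3-methoxy-4-(methoxymethoxy)benzoate F3. An intramolecular McMurry-type coupling of its ketone and ester carbonyl groups with low-valent titanium (TiCl3, Zn dust, DME, reflux) should then close the furan ring and give 15 directly.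

Step 11. The ene reaction may be slow at the fully substituted C2=C3 bond, oxidation may compete at the benzylic CH2 of the side chain, and selenous acid may hydrolyse the protecting groups and so expose the phenol to oxidation. The fallback replaces the direct oxidation by halogenation and oxygen transfer; it sets out from 15 and comes back at 16. Wohl–Ziegler bromination (NBS, AIBN, PhCF3, 80 °C) should give {3-[3-(bromomethyl)-7-methoxy-2-[3-methoxy-4-(methoxymethoxy)phenyl]-1-benzofuran-5-yl]propoxy}(tert-butyl)dimethylsilane F4, and Kornblum oxidation (DMSO, NaHCO3, 80 °C) should convert it into 16.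

Step 4. The sulfinic acid may cleave the silyl ether, and the benzylic cation may alkylate a second electron-rich arene instead of being captured by sulfinate. The fallback gives up the silyl ether during the acidic step and restores it afterwards; it sets out from 4 and comes back at 5. Treatment of 4 with TolSO2Na and aq. HCl in THF at rt, run until desilylation is complete, should give 4-(3-hydroxypropyl)-2-methoxy-6-[1-(p-tolylsulfonyl)ethyl]phenol F5. Silylation of the primary alcohol (TBSCl, imidazole, CH2Cl2, 0 °C), which the hindered phenol should not undergo, returns 5.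

Further compounds
F1 | step 9 | 1-{2-hydroxy-3-methoxy-5-[3-(tert-butyldimethylsilyloxy)propyl]phenyl}ethan-1-one | COc1cc(CCCO[Si](C)(C)C(C)(C)C)cc(C(C)=O)c1O
F2 | step 9 | 3-methoxy-4-(methoxymethoxy)benzoic acid | COCOc1ccc(C(=O)O)cc1OC
F3 | step 9 | 2-acetyl-6-methoxy-4-[3-(tert-butyldimethylsilyloxy)propyl]phenyl 3-methoxy-4-(methoxymethoxy)benzoate | COCOc1ccc(C(=O)Oc2c(OC)cc(CCCO[Si](C)(C)C(C)(C)C)cc2C(C)=O)cc1OC
F4 | step 11 | {3-[3-(bromomethyl)-7-methoxy-2-[3-methoxy-4-(methoxymethoxy)phenyl]-1-benzofuran-5-yl]propoxy}(tert-butyl)dimethylsilane | BrCc1c(-c2ccc(OCOC)c(OC)c2)oc2c(OC)cc(CCCO[Si](C)(C)C(C)(C)C)cc12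
F5 | step 4 | 4-(3-hydroxypropyl)-2-methoxy-6-[1-(p-tolylsulfonyl)ethyl]phenol, racemic | COc1cc(CCCO)cc(C(C)S(=O)(=O)c2ccc(C)cc2)c1O
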